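**Retrosynthetic overview**
1. The C5–prenyl bond comes from an aromatic Claisen [3,3] shift of the 6-O-(1,1-dimethylallyl) ether 17. This is the last step.
2. The CMe2OH group comes from MeMgBr addition to the dihydrobenzofuran-2-carboxylate 11.
3. The O1–C2 bond comes from an intramolecular Mitsunobu closure of the (R)-α-hydroxy ester 9 with inversion. This dihydrofuran is the only ring built; both benzene rings are bought.
4. The C3–C3a bond comes from an aryl-metal opening of methyl (2R)-glycidate 5 (L-serine series), which supplies the only stereocentre.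
5. The Z-stilbene comes from a Wittig reaction assisted by the ortho-bromine of aldehyde 2, which is made by bromination of commercial 1.

Assumption: C-2 of the target reads as (S) from the SMILES, and methyl (2R)-glycidate is taken as a catalogue chemical. All Z-stilbenes are handled with exclusion of light.

**Step 1**
Reactants: 1 3,5-bis(benzyloxy)benzaldehyde
Product: 2 3,5-bis(benzyloxy)-2-bromobenzaldehyde
Conditions: NBS (1.05 equiv), MeCN, 0 °C to rt, dark
Reagents that add atoms: N-bromosuccinimide, O=C1CCC(=O)N1Br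
Why: Electrophilic aromatic bromination goes to C-2, which is ortho to one benzyloxy group and para to the other, because C-4 between them is shielded and the polar solvent in the dark suppresses benzylic radical bromination.

**Step 2**
Reactants: 2 3,5-bis(benzyloxy)-2-bromobenzaldehyde; 3 benzyltriphenylphosphonium bromide
Product: 4 1,5-bis(benzyloxy)-2-bromo-3-[(Z)-2-phenylethenyl]benzene
Conditions: 3 (1.2 equiv), NaN(SiMe3)2 (1.15 equiv), THF, −78 °C; then 2, −78 °C to rt; Z isomer separated on silica
Reagents that add atoms: none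
Why: This is a Wittig olefination with a semistabilised ylide under lithium-free kinetic control, where the ortho-bromine on the aldehyde raises the cis selectivity (expected Z/E about 6:1) and the minor E isomer is removed by chromatography.

**Step 3**
Reactants: 4 1,5-bis(benzyloxy)-2-bromo-3-[(Z)-2-phenylethenyl]benzene; 5 methyl (2R)-oxirane-2-carboxylate
Product: 8 methyl (2R)-3-{2,4-bis(benzyloxy)-6-[(Z)-2-phenylethenyl]phenyl}-2-hydroxypropanoate, via aryllithium 6 (not isolated), via arylmagnesium bromide 7 (not isolated)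
Conditions: n-BuLi (1.05 equiv), THF, −78 °C; MgBr2·OEt2 (1.2 equiv), −78 to −30 °C; CuBr·SMe2 (15 mol %), 5 (1.5 equiv), −30 to 0 °C; then H2O
Reagents that add atoms: none
Why: Bromine–lithium exchange at −78 °C outruns addition to the stilbene and keeps the Z geometry, and the monovalent-copper-catalysed Grignard opening of the glycidic ester (SN2 at the unsubstituted C-3) leaves the C-2–O bond intact, so the (R) centre of 5 is carried over unchanged.

**Step 4**
Reactants: 8 methyl (2R)-3-{2,4-bis(benzyloxy)-6-[(Z)-2-phenylethenyl]phenyl}-2-hydroxypropanoate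
Product: 9 methyl (2R)-3-{2,4-dihydroxy-6-[(Z)-2-phenylethenyl]phenyl}-2-hydroxypropanoate
Conditions: BCl3 (5 equiv), pentamethylbenzene (6 equiv), CH2Cl2, −78 °C; cold pH 7 buffer; used at once
Reagents that add atoms: none
Why: This Lewis-acid debenzylation of aryl benzyl ethers uses pentamethylbenzene as a non-basic benzyl-cation scavenger and is mild enough at −78 °C for the Z-alkene, the methyl ester and the carbinol centre, while the neutral work-up avoids lactonisation.

**Step 5**
Reactants: 9 methyl (2R)-3-{2,4-dihydroxy-6-[(Z)-2-phenylethenyl]phenyl}-2-hydroxypropanoate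
Product: 11 methyl (2S)-6-hydroxy-4-[(Z)-2-phenylethenyl]-2,3-dihydro-1-benzofuran-2-carboxylate, via alkoxyphosphonium phenoxide 10 (not isolated)
Conditions: PPh3 (1.3 equiv), DIAD (1.3 equiv), THF (0.02 M), 0 °C to rt
Reagents that add atoms: none
Why: In this intramolecular Mitsunobu etherification the α-hydroxy ester carbon is activated on phosphorus and displaced 5-exo-tet by the ortho phenoxide with clean SN2 inversion, (R) to (S), while dilution holds back the remote phenol.

**Step 6**
Reactants: 11 methyl (2S)-6-hydroxy-4-[(Z)-2-phenylethenyl]-2,3-dihydro-1-benzofuran-2-carboxylate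
Product: 13 (2S)-2-(2-hydroxypropan-2-yl)-4-[(Z)-2-phenylethenyl]-2,3-dihydro-1-benzofuran-6-ol, via methyl ketone 12 (not isolated)
Conditions: MeMgBr (4.5 equiv), THF, −20 °C to rt; then H2O
Reagents that add atoms: methylmagnesium bromide, C[Mg]Br
Why: This is a double Grignard addition to the ester after deprotonation of the phenol, and because addition is faster than enolisation the (S) centre next to the carbonyl is kept and is configurationally safe afterwards.

**Step 7**
Reactants: 14 2-methylbut-3-en-2-ol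
Product: 16 tert-butyl 2-methylbut-3-en-2-yl carbonate, via lithium alkoxide 15 (not isolated)
Conditions: n-BuLi (1.0 equiv), THF, 0 °C; Boc2O (1.05 equiv), 0 °C to rt; then H2O
Reagents that add atoms: di-tert-butyl dicarbonate, CC(C)(C)OC(=O)OC(=O)OC(C)(C)C
Why: O-acylation of the tertiary lithium alkoxide with Boc2O gives the mixed carbonate that serves as the allyl donor.

**Step 8**
Reactants: 13 (2S)-2-(2-hydroxypropan-2-yl)-4-[(Z)-2-phenylethenyl]-2,3-dihydro-1-benzofuran-6-ol; 16 tert-butyl 2-methylbut-3-en-2-yl carbonate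
Product: 17 2-{(2S)-6-[(2-methylbut-3-en-2-yl)oxy]-4-[(Z)-2-phenylethenyl]-2,3-dihydro-1-benzofuran-2-yl}propan-2-ol
Conditions: Pd(PPh3)4 (5 mol %), 16 (2 equiv), THF, 0–5 °C; Et3N-washed silica
Reagents that add atoms: none
Why: In this Tsuji–Trost O-allylation with zerovalent palladium, decarboxylative ionisation releases tert-butoxide that deprotonates only the phenol, and the phenoxide attacks the more substituted allyl terminus under kinetic control, leaving the tertiary alcohol and C-2 untouched.

**Step 9**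
Reactants: 17 2-{(2S)-6-[(2-methylbut-3-en-2-yl)oxy]-4-[(Z)-2-phenylethenyl]-2,3-dihydro-1-benzofuran-2-yl}propan-2-ol
Product: 19 (2S)-2-(2-hydroxypropan-2-yl)-5-(3-methylbut-2-en-1-yl)-4-[(Z)-2-phenylethenyl]-2,3-dihydro-1-benzofuran-6-ol, via ortho-dienone 18 (not isolated)
Conditions: PhNEt2 (degassed), 130 °C, Ar, dark, 3 h
Reagents that add atoms: none
Why: The aromatic Claisen rearrangement ([3,3]-sigmatropic shift) bonds the unsubstituted allyl terminus to C-5, the ortho site para to O-1 that meta-alkoxy aryl allyl ethers prefer over the site between the two oxygens, and tautomerisation of the dienone restores the phenol while the basic solvent prevents chroman formation and neither C-2 nor the Z-alkene is touched at this temperature.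

**Compound list**
1 | 3,5-bis(benzyloxy)benzaldehyde | O=Cc1cc(OCc2ccccc2)cc(OCc2ccccc2)c1 | starting material
2 | 3,5-bis(benzyloxy)-2-bromobenzaldehyde | O=Cc1cc(OCc2ccccc2)cc(OCc2ccccc2)c1Br | intermediate
3 | benzyltriphenylphosphonium bromide | [Br-].c1ccccc1C[P+](c1ccccc1)(c1ccccc1)c1ccccc1 | starting material
4 | 1,5-bis(benzyloxy)-2-bromo-3-[(Z)-2-phenylethenyl]benzene | Brc1c(OCc2ccccc2)cc(OCc2ccccc2)cc1/C=C\c1ccccc1 | intermediate
5 | methyl (2R)-oxirane-2-carboxylate (methyl (R)-glycidate) | COC(=O)[C@H]1CO1 | starting material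
6 | {2,4-bis(benzyloxy)-6-[(Z)-2-phenylethenyl]phenyl}lithium | [Li]c1c(OCc2ccccc2)cc(OCc2ccccc2)cc1/C=C\c1ccccc1 | intermediate (not isolated)
7 | {2,4-bis(benzyloxy)-6-[(Z)-2-phenylethenyl]phenyl}magnesium bromide | Br[Mg]c1c(OCc2ccccc2)cc(OCc2ccccc2)cc1/C=C\c1ccccc1 | intermediate (not isolated)
8 | methyl (2R)-3-{2,4-bis(benzyloxy)-6-[(Z)-2-phenylethenyl]phenyl}-2-hydroxypropanoate | COC(=O)[C@H](O)Cc1c(OCc2ccccc2)cc(OCc2ccccc2)cc1/C=C\c1ccccc1 | intermediate
9 | methyl (2R)-3-{2,4-dihydroxy-6-[(Z)-2-phenylethenyl]phenyl}-2-hydroxypropanoate | COC(=O)[C@H](O)Cc1c(O)cc(O)cc1/C=C\c1ccccc1 | intermediate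
10 | (2R)-alkoxy(triphenyl)phosphonium phenoxide zwitterion derived from 9 | COC(=O)[C@H](O[P+](c1ccccc1)(c1ccccc1)c1ccccc1)Cc1c([O-])cc(O)cc1/C=C\c1ccccc1 | intermediate (not isolated)
11 | methyl (2S)-6-hydroxy-4-[(Z)-2-phenylethenyl]-2,3-dihydro-1-benzofuran-2-carboxylate | COC(=O)[C@@H]1Cc2c(O1)cc(O)cc2/C=C\c1ccccc1 | intermediate
12 | 1-{(2S)-6-hydroxy-4-[(Z)-2-phenylethenyl]-2,3-dihydro-1-benzofuran-2-yl}ethan-1-one (present as its bromomagnesium phenoxide, drawn neutral) | CC(=O)[C@@H]1Cc2c(O1)cc(O)cc2/C=C\c1ccccc1 | intermediate (not isolated)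
13 | (2S)-2-(2-hydroxypropan-2-yl)-4-[(Z)-2-phenylethenyl]-2,3-dihydro-1-benzofuran-6-ol | CC(C)(O)[C@@H]1Cc2c(O1)cc(O)cc2/C=C\c1ccccc1 | intermediate
14 | 2-methylbut-3-en-2-ol | C=CC(C)(C)O | starting material
15 | lithium 2-methylbut-3-en-2-olate | [Li+].[O-]C(C)(C)C=C | intermediate (not isolated)
16 | tert-butyl 2-methylbut-3-en-2-yl carbonate | C=CC(C)(C)OC(=O)OC(C)(C)C | intermediate
17 | 2-{(2S)-6-[(2-methylbut-3-en-2-yl)oxy]-4-[(Z)-2-phenylethenyl]-2,3-dihydro-1-benzofuran-2-yl}propan-2-ol | CC(C)(O)[C@@H]1Cc2c(O1)cc(OC(C)(C)C=C)cc2/C=C\c1ccccc1 | intermediate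
18 | (2S)-2-(2-hydroxypropan-2-yl)-5-(3-methylbut-2-en-1-yl)-4-[(Z)-2-phenylethenyl]-3,5-dihydro-1-benzofuran-6(2H)-one (transient sp3 C-5, both epimers) | CC(C)(O)[C@@H]1CC2=C(/C=C\c3ccccc3)C(CC=C(C)C)C(=O)C=C2O1 | intermediate (not isolated)
19 | (2S)-2-(2-hydroxypropan-2-yl)-5-(3-methylbut-2-en-1-yl)-4-[(Z)-2-phenylethenyl]-2,3-dihydro-1-benzofuran-6-ol | CC(C)=CCc1c(O)cc2c(c1/C=C\c1ccccc1)C[C@@H](C(C)(C)O)O2 | target

**Step count**
- Total steps: 9.
- Longest linear sequence: 8 (steps 1–6, 8 and 9). Step 7 is a side branch.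

**Steps most likely to fail**

**Step 3.** The aryl nucleophile is flanked on both sides, carries a Z-alkene, and has to open the epoxide faster than it attacks the ester. The fallback sets out from 2 and comes back at 8. It makes the Z-alkene only after the C–C bond is in place.
- Compound 2 is homologated with dimethyl (1-diazo-2-oxopropyl)phosphonate and K2CO3 in MeOH (Seyferth–Gilbert reaction in its Ohira–Bestmann form) to 1,5-bis(benzyloxy)-2-bromo-3-ethynylbenzene F1.
- F1 is coupled with iodobenzene (PdCl2(PPh3)2, CuI, Et3N, rt; Sonogashira). The hindered, electron-rich C–Br bond stays intact, giving 1,5-bis(benzyloxy)-2-bromo-3-(phenylethynyl)benzene F2.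
- This slimmer, alkene-free bromide is taken through bromine–lithium exchange, MgBr2 and the CuBr·SMe2-catalysed opening of 5. The product is methyl (2R)-3-[2,4-bis(benzyloxy)-6-(phenylethynyl)phenyl]-2-hydroxypropanoate F3.
- Semihydrogenation of F3 (H2, Pd/CaCO3 poisoned with Pb(OAc)2, quinoline, EtOAc) then gives 8 with cis geometry.

**Step 5.** Three side reactions can compete with ring closure: lactonisation of 9 to a 3-hydroxydihydrocoumarin, elimination to a cinnamate, and intermolecular etherification at the remote phenol. The fallback sets out from 8 and comes back at 11. It activates the carbinol before the phenols are unmasked.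
- MsCl and Et3N in CH2Cl2 at 0 °C give methyl (2R)-3-{2,4-bis(benzyloxy)-6-[(Z)-2-phenylethenyl]phenyl}-2-[(methylsulfonyl)oxy]propanoate F4.
- BCl3 and pentamethylbenzene at −78 °C give methyl (2R)-3-{2,4-dihydroxy-6-[(Z)-2-phenylethenyl]phenyl}-2-[(methylsulfonyl)oxy]propanoate F5.
- K2CO3 in acetone at rt closes the ring by an intramolecular Williamson SN2 reaction with the same single inversion, giving 11.

**Step 9.** The allyl group may go partly to C-7, next to the less crowded side, and the tertiary ether may lose isoprene. The C-7 isomer would have to be separated on silica. The fallback sets out from 13 and comes back at 19. It replaces the rearrangement by halogenation and cross-coupling.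
- N-iodosuccinimide (1.0 equiv) in MeCN at −20 °C in the dark iodinates the position ortho to the phenol and para to O-1. This gives (2S)-2-(2-hydroxypropan-2-yl)-5-iodo-4-[(Z)-2-phenylethenyl]-2,3-dihydro-1-benzofuran-6-ol F6.
- Stille coupling of F6 with tributyl(3-methylbut-2-en-1-yl)stannane (Pd(PPh3)4, DMF, 80 °C) gives 19 with the linear prenyl group.

**Further compounds**
F1 | step 3 | 1,5-bis(benzyloxy)-2-bromo-3-ethynylbenzene | C#Cc1cc(OCc2ccccc2)cc(OCc2ccccc2)c1Br
F2 | step 3 | 1,5-bis(benzyloxy)-2-bromo-3-(phenylethynyl)benzene | Brc1c(OCc2ccccc2)cc(OCc2ccccc2)cc1C#Cc1ccccc1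
F3 | step 3 | methyl (2R)-3-[2,4-bis(benzyloxy)-6-(phenylethynyl)phenyl]-2-hydroxypropanoate | COC(=O)[C@H](O)Cc1c(OCc2ccccc2)cc(OCc2ccccc2)cc1C#Cc1ccccc1
F4 | step 5 | methyl (2R)-3-{2,4-bis(benzyloxy)-6-[(Z)-2-phenylethenyl]phenyl}-2-[(methylsulfonyl)oxy]propanoate | COC(=O)[C@H](OS(C)(=O)=O)Cc1c(OCc2ccccc2)cc(OCc2ccccc2)cc1/C=C\c1ccccc1
F5 | step 5 | methyl (2R)-3-{2,4-dihydroxy-6-[(Z)-2-phenylethenyl]phenyl}-2-[(methylsulfonyl)oxy]propanoate | COC(=O)[C@H](OS(C)(=O)=O)Cc1c(O)cc(O)cc1/C=C\c1ccccc1
F6 | step 9 | (2S)-2-(2-hydroxypropan-2-yl)-5-iodo-4-[(Z)-2-phenylethenyl]-2,3-dihydro-1-benzofuran-6-ol | CC(C)(O)[C@@H]1Cc2c(O1)cc(O)c(I)c2/C=C\c1ccccc1
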